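**Plan**
- Retrosynthesis: the C5–O bond is cut back to C5–B and then to C5–H; next the acetyl C–O bond at C2; last the bond between the first two chain carbons, as a Wittig alkene, giving o-vanillin and a C14 phosphonium salt.
- Forward: the C14 unit is joined to the aldehyde carbon of o-vanillin, the alkene is hydrogenated, the only phenol is acetylated, and then C5–H becomes C5–Bpin and finally C5–OH. No ring is formed; the benzene ring comes from o-vanillin.
- Enabling feature: with the ring numbered C1 (pentadecyl), C2 (OAc), C3 (OMe), C4 (H), C5 (OH), C6 (H), C5–H is the only ring C–H with no ortho substituent, and C5 is where the free hydroxyl belongs.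
- Stereochemistry: the target has no stereocentre; the Wittig alkene geometry is erased by hydrogenation.

Key step: step 5

Assumption: the Wittig product is carried forward as an E/Z mixture (Z expected to predominate), because the next step removes the double bond.

**Route**

Step 1
Reactants: 1 1-bromotetradecane; 2 triphenylphosphine
Product: 3 tetradecyltriphenylphosphonium bromide
Conditions: MeCN, reflux; precipitate from Et2O
Reagents that add atoms: none
Why: SN2 quaternisation of triphenylphosphine by an unhindered primary alkyl bromide (phosphonium salt formation) is reliable and should give a crystalline salt.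

Step 2
Reactants: 3 tetradecyltriphenylphosphonium bromide; 4 o-vanillin (2-hydroxy-3-methoxybenzaldehyde)
Product: 6 2-methoxy-6-[(1Z)-pentadec-1-en-1-yl]phenol as the expected major isomer of an E/Z mixture, via tetradecylidenetriphenylphosphorane 5 (not isolated)
Conditions: 3 (1.3 equiv), KOtBu (2.4 equiv), THF, 0 °C; then 4, 0 °C to rt; 1 M HCl work-up
Reagents that add atoms: none
Why: Wittig olefination in which the extra base converts the phenol into its potassium phenoxide so that the non-stabilised ylide is not quenched and still adds to the aldehyde, as in the routine olefination of salicylaldehydes with excess base.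

Step 3
Reactants: 6 2-methoxy-6-(pentadec-1-en-1-yl)phenol (E/Z mixture)
Product: 7 2-methoxy-6-pentadecylphenol
Conditions: H2 (1 atm), 10% Pd/C, EtOAc, rt
Reagents that add atoms: none
Why: Heterogeneous catalytic hydrogenation of a disubstituted styrenic alkene over Pd/C should be fast and should leave the aryl methyl ether and the phenol untouched.

Step 4
Reactants: 7 2-methoxy-6-pentadecylphenol
Product: 8 2-methoxy-6-pentadecylphenyl acetate
Conditions: Ac2O, pyridine, DMAP (cat.), rt
Reagents that add atoms: acetic anhydride, CC(=O)OC(C)=O
Why: DMAP-catalysed acylation through the N-acetylpyridinium ion should overcome the hindrance of the 2,6-disubstituted phenol, and since this is the only hydroxyl in the molecule no selectivity is required.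

Step 5
Reactants: 8 2-methoxy-6-pentadecylphenyl acetate; 9 bis(pinacolato)diboron
Product: 10 2-methoxy-6-pentadecyl-4-(4,4,5,5-tetramethyl-1,3,2-dioxaborolan-2-yl)phenyl acetate
Conditions: [Ir(cod)OMe]2 (1.5 mol%), 4,4'-di-tert-butyl-2,2'-bipyridine (3 mol%), B2pin2 (1.0 equiv), THF, 80 °C, sealed tube, N2
Reagents that add atoms: none
Why: Iridium-catalysed aromatic C–H borylation, in which the precatalyst, the bipyridine and B2pin2 form a tris(boryl) complex of trivalent iridium that cleaves an arene C–H bond and then releases the aryl boronate by C–B reductive elimination, the boryl complex being regenerated by B2pin2. The closest known reaction type is the borylation of 1,2,3-trisubstituted benzenes at the 5-position, which forms the C5–B bond of 10 as the single new skeletal bond. No ring is closed and no stereocentre is created. The step needs site selectivity among three ring C–H bonds, and sterics should secure it: C4–H lies next to OMe, C6–H next to the pentadecyl chain, and only C5–H has hydrogen on both neighbouring carbons. A second borylation is not expected, since every remaining ring C–H would then be flanked on both sides, and the sp3 C–H bonds of the chain and the acetyl group are inert with this ligand at this temperature. The acetate sits between two substituents and has no free ortho position, so it can neither direct the catalyst nor be lost.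

Step 6
Reactants: 10 2-methoxy-6-pentadecyl-4-(4,4,5,5-tetramethyl-1,3,2-dioxaborolan-2-yl)phenyl acetate
Product: 12 4-hydroxy-2-methoxy-6-pentadecylphenyl acetate (target), via aryl pinacol borate 11 (not isolated)
Conditions: Oxone (2KHSO5·KHSO4·K2SO4, 1 equiv), acetone/H2O (1:1), rt, short reaction time; aq. NaHSO3 quench
Reagents that add atoms: potassium peroxymonosulfate (KHSO5, the active component of Oxone), [K+].[O-]S(=O)(=O)OO
Why: Oxidation of an aryl boronate by peroxymonosulfate, in which the peroxide oxygen adds to boron, the aryl group migrates from boron to oxygen at the same carbon and the resulting borate is hydrolysed by the aqueous medium, under brief, non-basic conditions that the hindered aryl acetate should survive.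

**Compound list**
1 | 1-bromotetradecane | CCCCCCCCCCCCCCBr | starting material
2 | triphenylphosphine | c1ccc(cc1)P(c1ccccc1)c1ccccc1 | starting material
3 | tetradecyltriphenylphosphonium bromide | CCCCCCCCCCCCCC[P+](c1ccccc1)(c1ccccc1)c1ccccc1.[Br-] | intermediate
4 | o-vanillin (2-hydroxy-3-methoxybenzaldehyde) | COc1cccc(C=O)c1O | starting material
5 | tetradecylidenetriphenylphosphorane (ylide, not isolated) | CCCCCCCCCCCCCC=P(c1ccccc1)(c1ccccc1)c1ccccc1 | intermediate
6 | 2-methoxy-6-[(1Z)-pentadec-1-en-1-yl]phenol (expected major isomer; E/Z mixture used) | CCCCCCCCCCCCC/C=C\c1cccc(OC)c1O | intermediate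
7 | 2-methoxy-6-pentadecylphenol | CCCCCCCCCCCCCCCc1cccc(OC)c1O | intermediate
8 | 2-methoxy-6-pentadecylphenyl acetate | CCCCCCCCCCCCCCCc1cccc(OC)c1OC(C)=O | intermediate
9 | bis(pinacolato)diboron | CC1(C)OB(OC1(C)C)B1OC(C)(C)C(C)(C)O1 | starting material
10 | 2-methoxy-6-pentadecyl-4-(4,4,5,5-tetramethyl-1,3,2-dioxaborolan-2-yl)phenyl acetate | CCCCCCCCCCCCCCCc1cc(B2OC(C)(C)C(C)(C)O2)cc(OC)c1OC(C)=O | intermediate
11 | 2-methoxy-6-pentadecyl-4-[(4,4,5,5-tetramethyl-1,3,2-dioxaborolan-2-yl)oxy]phenyl acetate (aryl pinacol borate, not isolated) | CCCCCCCCCCCCCCCc1cc(OB2OC(C)(C)C(C)(C)O2)cc(OC)c1OC(C)=O | intermediate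
12 | 4-hydroxy-2-methoxy-6-pentadecylphenyl acetate | CCCCCCCCCCCCCCCc1cc(O)cc(OC)c1OC(C)=O | target

**Summary**
Total step count: 6. Longest linear sequence: 6 steps (from 1-bromotetradecane; o-vanillin enters at step 2).

**Steps most likely to fail**

Step 5. The borylation may stall through catalyst inhibition by trace impurities, or some borylation may occur next to the methoxy group. Fallback: setting out from phenol 7, electrophilic bromination (NBS, MeCN, 0 °C) should go para to the hydroxyl, whose two ortho positions are blocked, giving 4-bromo-2-methoxy-6-pentadecylphenol F1. Acetylation (Ac2O, pyridine, DMAP) should then give 4-bromo-2-methoxy-6-pentadecylphenyl acetate F2. Miyaura borylation of F2 with 9 (Pd(dppf)Cl2, KOAc, dioxane, 80 °C) returns to the route at boronate 10.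

Step 6. The electron-rich phenol may be oxidised further by the peroxide reagent, or the acetate may be cleaved during oxidation or work-up. Fallback: setting out from boronate 10, oxidation under basic conditions that deliberately sacrifice the acetate (H2O2, aq. NaOH, THF, 0 °C; Na2S2O4 in the acidic work-up) should give 2-methoxy-6-pentadecylbenzene-1,4-diol F3. Exhaustive acetylation (Ac2O, pyridine, DMAP) should give 2-methoxy-6-pentadecyl-1,4-phenylene diacetate F4. Selective methanolysis (K2CO3, MeOH, 0 °C, under argon) should remove only the unhindered C5 acetate, since the C2 acetate is shielded by OMe and the chain, which returns to the route at target 12.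

Step 2. The phenoxide formed from the free phenol may deactivate the aldehyde so that the olefination stalls, or it may consume ylide. Fallback: setting out from o-vanillin 4, benzylation (BnBr, K2CO3, DMF) should give 2-(benzyloxy)-3-methoxybenzaldehyde F5. Wittig reaction with ylide 5 (from 3 and one equivalent of KOtBu, THF) should give 2-(benzyloxy)-1-methoxy-3-[(1Z)-pentadec-1-en-1-yl]benzene F6 as an E/Z mixture. Hydrogenation (H2, Pd/C, EtOAc/EtOH) should saturate the alkene and cleave the benzyl ether in one operation, returning to the route at phenol 7.

**Further compounds**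
F1 | step 5 | 4-bromo-2-methoxy-6-pentadecylphenol | CCCCCCCCCCCCCCCc1cc(Br)cc(OC)c1O
F2 | step 5 | 4-bromo-2-methoxy-6-pentadecylphenyl acetate | CCCCCCCCCCCCCCCc1cc(Br)cc(OC)c1OC(C)=O
F3 | step 6 | 2-methoxy-6-pentadecylbenzene-1,4-diol | CCCCCCCCCCCCCCCc1cc(O)cc(OC)c1O
F4 | step 6 | 2-methoxy-6-pentadecyl-1,4-phenylene diacetate | CCCCCCCCCCCCCCCc1cc(OC(C)=O)cc(OC)c1OC(C)=O
F5 | step 2 | 2-(benzyloxy)-3-methoxybenzaldehyde | COc1cccc(C=O)c1OCc1ccccc1
F6 | step 2 | 2-(benzyloxy)-1-methoxy-3-[(1Z)-pentadec-1-en-1-yl]benzene (expected major isomer; E/Z mixture) | CCCCCCCCCCCCC/C=C\c1cccc(OC)c1OCc1ccccc1
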